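You charge L with 3.00 mM to spare over E, so E goes down along a slow tail and Z arrives over a spread of times.

    Z → X (k1 = 0.0188 s⁻¹)
    E + L → Z + J (k2 = 2.97 M⁻¹ s⁻¹)
    Z ⇌ D (K3 = 0.369, k3 = 0.105 s⁻¹)
    Z ⇌ G (K4 = 2.37, k4 = 0.0424 s⁻¹)
    Q ⇌ D, rate k5*(cs5 - [D]) while solid is left; crystals form when [D] > cs5 (cs5 = 4.0 mM, k5 = 1.02 s⁻¹)

E 10 mM; L 1.30 equiv; time 4.0 min

- how much D and Q together there is at 4.0 min, in percent of the E charged
- concentration of D in solution at 4.0 min, in percent of saturation

Here is my reckoning. Z and D exchange with a relaxation half-life of 1.78 s, far shorter than the run, and D takes 27.0 % of the two. Even the whole charge held that way gives [D] of 2.70 mM, less than the solubility, so I expect no Q.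

Now treat Z, D and G as one pool in pre-equilibrium. Its parts stand as 1 to 0.369 to 2.37, so Z is 26.7 % of it and D is 9.87 %. Replace the feed curve by its mean: let all E become Z at one moment, 49.4 s, which is the logarithm of L charged over L to spare, divided by the rate constant times [E] at the start. The leak number, the time after that moment multiplied by the rate constant of Z to X and by Z's share of the pool, is 0.958. It counts pool lifetimes passed, and the part of the charge not turned into X is e to the minus N, 38.3 %. This gives y of 3.78 % and sat of 9.46 %.

One number is not quite enough, though. Z leaks at 0.0188 s⁻¹, about as fast as G returns at 0.0179 s⁻¹, so G lags and my figure should run high.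

The forecast says 3.05 % and 7.6 %, below mine, and it gets there by “Convolving the E consumption by hand”.

The flask gives 3.08 % and 7.69 %, with Q at 0 %, so the forecast held. G stands at 2.93 times Z, above 2.37. The part of the charge that is not X is 38.4 %, as e to the minus N said.

Read at 10 min, the same flask has a leak number of 2.77, which gives y of 0.619 %. The simulation gives 0.723 %, above the reckoning this time.

All constants were drawn at random within sensible limits; no experiment stands behind them.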